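By the reactions considered, [starting material] + [target] + [spent catalyst] stays at the charge of starting material, and [free catalyst] + [spent catalyst] stays at the charge of catalyst. The runs are therefore compared in mM of target, not in percent.

| flask | starting material | gas phase | free catalyst | remark | time |
|---|---|---|---|---|---|
| midnight | 13 mM | 5.9 mM (held) | 3 mM | run made earlier |  |
| autumn | 30 mM | 5.9 mM (held) | 3 mM | run made earlier |  |
| winter | 20 mM | 5.9 mM (held) | 6 mM | run made earlier |  |
| flask | 20 mM | 5.9 mM (held) | 3.0 mM |  | 6.0 d |

| run | time / d | target / % |
|---|---|---|
| midnight | 0.500 | 4.7 |
| midnight | 1.25 | 16.3 |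
| midnight | 2.50 | 34.2 |
| midnight | 4.00 | 48.6 |
| midnight | 6.00 | 58.7 |
| midnight | 8.00 | 62.2 |
| autumn | 0.625 | 4.3 |
| autumn | 1.04 | 8.6 |
| autumn | 1.67 | 14.1 |
| autumn | 2.50 | 21.4 |
| autumn | 4.00 | 31.3 |
| autumn | 8.00 | 45.7 |
| winter | 0.625 | 8.0 |
| winter | 1.04 | 12.7 |
| winter | 2.08 | 25.6 |
| winter | 4.00 | 40.8 |
| winter | 8.00 | 54.2 |

(each reading ± 0.3 percentage points)

- at the start none of the gas is dissolved
- what was read earlier has a scatter of 0.3 percentage points, one standard deviation
- reactions considered so far: gas phase <-> dissolved gas; starting material + dissolved gas + free catalyst -> free catalyst + target; free catalyst + target -> spent catalyst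

- north: doubling the transfer coefficient of the gas phase, all else as stated
- west: doubling the saturation concentration of gas phase, all else as stated
- south-east: doubling the amount of free catalyst, all else as stated

- target at 6.0 d, in percent of the starting material charged
- concentration of dissolved gas in solution at 40 h, in percent of saturation
- the change that raises the amount of target at 6.0 d, in percent of the starting material charged most ("none" if none brings more than 2 percentage points) (north / west / south-east / none)
- amount of target at 6.0 d, in percent of the starting material charged, after west

1. Dissolving comes first. The gas starts undissolved, and the midnight run makes target at 1.22 mM d⁻¹ up to 0.500 d, then at 2.01 mM d⁻¹ up to 1.25 d, which is faster than at the start.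

2. Next, target in mM grows less than the charge. At 2.50 d the midnight run holds 4.45 mM of target and the autumn run 6.42 mM. These readings give 0.439 for the charge exponent, the apparent order in starting material: the logarithm of the ratio of target in mM over the logarithm of the ratio of charges, at one time with gas and catalyst equal. Zero on this scale means the same mM from any charge, and one the same percent, so this reading lies nearer zero than one.

3. Between 4.00 d and 8.00 d the midnight run makes 0.442 mM d⁻¹, less than the 1.08 mM d⁻¹ of the autumn run. The exponent climbs to 0.474 at 4.00 d and 0.631 at 8.00 d.

4. For the flask at 6.0 d, halfway between these readings, the exponent is taken as 0.553. Scaling the 58.7% of the midnight run from 13 mM to 20 mM gives 48.4% of target.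

The forecast gives 47.5% (45% to 50%), 42% of saturation at 40 h, west as the best change and 68% after it, holding that “doubling saturation doubles both supply and driving force”.

The flask gives 49.9% of target and 24.4% of saturation at 40 h. The best change is west, with gains of 20 percentage points for west, 11 points for north and 0.49 points for south-east, and west reaches 69.9%.

    gas phase ⇌ dissolved gas, rate k1*(csat - [dissolved gas]) (kL = 0.0280 h⁻¹)
    starting material + dissolved gas + free catalyst → free catalyst + target (k = 1800 M⁻² h⁻¹)
    free catalyst + target → spent catalyst (k = 1.50 M⁻¹ h⁻¹)

The exponent's 48.4% lies 1.5 points below the flask. In the flask at 2.50 d, each step taken net, target is made 5.21 times faster than it is used up, and at 6.00 d still 3.35 times faster, with free catalyst at 28.4% of its charge at that later time. Of the starting material charged to the flask, 39.3% remains at 6.00 d and 10.7% is held in spent catalyst. For the flask stopped at 2.5 d, the exponent 0.439 scales the 34.2% of the midnight run to 26.9%; the computed result is 27.4%.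

All runs are calculated on assumed constants.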